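**Retrosynthetic overview**
1. Feature used: the ring-A enone C2(=O)–C1=C10 carries the quaternary C9 (methyl C20, chain C11–C15, ring-B carbon C8) on its β-carbon C10, and C11 lies one atom from the α-carbon C1. This is the imprint of an alkene C9=C11 added across C1=C10 and cut again at C1–C11.
2. Target 30 ⇐ O15 desilylation ⇐ C1=C10 dehydrogenation ⇐ SmI2 cleavage of C1–C11 ⇐ cyclobutyl ketone 26 ⇐ intramolecular [2+2] of enone 25 (C9–C10 closes ring B, C1–C11 closes the four-membered ring).
3. 25 ⇐ aldol condensation (C1–C10, ring A) of a keto aldehyde released from menthyloxy lactone 22; C5 from anti conjugate addition of alkylmagnesium bromide 15 to furanone 14; C4 from two lactone alkylations.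
4. Chain bromide 13 ⇐ Johnson–Claisen rearrangement (C7–C8 bond, C8, E alkene) of allylic alcohol 9 (CBS reduction); C13 from monoester 1.
5. Ring order: ring A (step 13), then ring B and the cyclobutane together (step 14); the cyclobutane is opened in step 15.

Key step: step 14

Remark: atoms are labelled as in the halimane skeleton (C19 methyl and C18 ester carbon on C4, C17 methyl on C8, C20 methyl on C9, side chain C11–C15 with methyl C16 on C13); C13 is separated from C9 by two carbons (C11, C12), so the photo-substrate alkene C9=C11 carries C12 directly on C13; 1, 6 and 14 are taken to be catalogue compounds.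
Abbreviations in names: Ch = (3R,4E,7R)-9-(tert-butyldimethylsilyloxy)-3,4,7-trimethylnon-4-en-1-yl (C6–C15); Men = menthyl; TBS = tert-butyldimethylsilyl.

Step 1
Reactants: 1 (R)-5-methoxy-3-methyl-5-oxopentanoic acid (methyl hydrogen (R)-3-methylglutarate)
Product: 3 (S)-4-methyltetrahydro-2H-pyran-2-one, via (S)-5-hydroxy-3-methylpentanoic acid 2 (not isolated)
Conditions: LiBH4 (2 equiv), THF, 0 °C to rt; then 2 M HCl, rt
Reagents that add atoms: none
Why: Chemoselective borohydride reduction of the ester beside the lithium carboxylate, then acid lactonisation, should make the old acid carbon C11 and the old ester carbon C15 without touching C13.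

Step 2
Reactants: 3 (S)-4-methyltetrahydro-2H-pyran-2-one
Product: 4 (S)-5-hydroxy-N-methoxy-N,3-dimethylpentanamide
Conditions: MeNHOMe·HCl (1.5 equiv), i-PrMgCl (3 equiv), THF, −20 to 0 °C
Reagents that add atoms: N,O-dimethylhydroxylamine hydrochloride, CNOC.Cl
Why: Aminolysis of the lactone by the magnesium amide of N,O-dimethylhydroxylamine (Weinreb amide formation) should open the ring at C11 and free the C15 hydroxyl.

Step 3
Reactants: 4 (S)-5-hydroxy-N-methoxy-N,3-dimethylpentanamide
Product: 5 (S)-5-(tert-butyldimethylsilyloxy)-N-methoxy-N,3-dimethylpentanamide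
Conditions: TBSCl, imidazole, DMF, rt
Reagents that add atoms: tert-butyldimethylsilyl chloride, CC(C)(C)[Si](C)(C)Cl
Why: Standard silylation of the primary alcohol; the silyl ether is meant to last until the final step.

Step 4
Reactants: 5 (S)-5-(tert-butyldimethylsilyloxy)-N-methoxy-N,3-dimethylpentanamide; 6 (E)-2-bromobut-2-ene
Product: 8 (2E,6S)-8-(tert-butyldimethylsilyloxy)-3,6-dimethyloct-2-en-4-one, via (Z)-but-2-en-2-yllithium 7 (not isolated)
Conditions: 6, t-BuLi (2 equiv), Et2O, −78 °C; then 5, −78 to 0 °C; H2O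
Reagents that add atoms: none
Why: Bromine–lithium exchange with retention of alkene geometry, then acylation of the alkenyllithium by the Weinreb amide, whose chelated tetrahedral adduct should prevent over-addition; this attaches C9, C20, C8 and C17 to C11.

Step 5
Reactants: 8 (2E,6S)-8-(tert-butyldimethylsilyloxy)-3,6-dimethyloct-2-en-4-one
Product: 9 (2E,4R,6S)-8-(tert-butyldimethylsilyloxy)-3,6-dimethyloct-2-en-4-ol
Conditions: (S)-2-methyl-CBS-oxazaborolidine [(S)-1-methyl-3,3-diphenyltetrahydro-1H,3H-pyrrolo[1,2-c][1,3,2]oxazaborole] (0.2 equiv), catecholborane, toluene, −78 °C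
Reagents that add atoms: none
Why: CBS reduction under reagent control, with the α-methylalkenyl group acting as the large substituent, so the (S)-catalyst should give the (R)-carbinol at C11.

Step 6
Reactants: 9 (2E,4R,6S)-8-(tert-butyldimethylsilyloxy)-3,6-dimethyloct-2-en-4-ol
Product: 11 ethyl (3R,4E,7R)-9-(tert-butyldimethylsilyloxy)-3,4,7-trimethylnon-4-enoate, via ketene acetal 10 (not isolated)
Conditions: MeC(OEt)3 (6 equiv), EtCO2H (cat.), xylene, 140 °C, EtOH distilled off
Reagents that add atoms: triethyl orthoacetate, CC(OCC)(OCC)OCC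
Why: Johnson–Claisen [3,3] rearrangement through a chair with the C12 chain equatorial should transfer the C11 carbinol configuration suprafacially to C8 (R), form the (E)-C9=C11 alkene and add C7 and C6.

Step 7
Reactants: 11 ethyl (3R,4E,7R)-9-(tert-butyldimethylsilyloxy)-3,4,7-trimethylnon-4-enoate
Product: 12 (3R,4E,7R)-9-(tert-butyldimethylsilyloxy)-3,4,7-trimethylnon-4-en-1-ol
Conditions: LiAlH4, THF, 0 °C
Reagents that add atoms: none
Why: Hydride reduction of the ester to the primary alcohol at C6; alkene and silyl ether are inert.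

Step 8
Reactants: 12 (3R,4E,7R)-9-(tert-butyldimethylsilyloxy)-3,4,7-trimethylnon-4-en-1-ol
Product: 13 (3R,4E,7R)-1-bromo-9-(tert-butyldimethylsilyloxy)-3,4,7-trimethylnon-4-ene
Conditions: CBr4, PPh3, 2,6-lutidine, CH2Cl2, 0 °C
Reagents that add atoms: tetrabromomethane, BrC(Br)(Br)Br
Why: Appel bromination of the primary alcohol under buffered conditions that should spare the silyl ether.

Step 9
Reactants: 13 (3R,4E,7R)-1-bromo-9-(tert-butyldimethylsilyloxy)-3,4,7-trimethylnon-4-ene; 14 5-(menthyloxy)furan-2(5H)-one (the usual acetal epimer, in the enantiomer selected for the (4R)-adduct 17)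
Product: 17 (4R)-4-Ch-5-(Men-oxy)dihydrofuran-2(3H)-one, via alkylmagnesium bromide 15 (not isolated), via silyl ketene acetal 16 (not isolated)
Conditions: 13, Mg, THF, 40 °C; then CuBr·SMe2 (10 mol %), TMSCl (2 equiv), 14, THF, −78 °C; 1 M HCl
Reagents that add atoms: none
Why: Copper-catalysed, TMSCl-accelerated conjugate addition of the Grignard reagent to the butenolide should occur anti to the menthyloxy group and so set C5; the acetal carbon is the later C10 at aldehyde level.

Step 10
Reactants: 17 (4R)-4-Ch-5-(Men-oxy)dihydrofuran-2(3H)-one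
Product: 19 (3R,4R)-3-allyl-4-Ch-5-(Men-oxy)dihydrofuran-2(3H)-one, via lithium enolate 18 (not isolated)
Conditions: LiN(i-Pr)2, THF, −78 °C; allyl bromide, DMPU, −78 to −40 °C
Reagents that add atoms: allyl bromide, C=CCBr
Why: Lactone enolate alkylation introduces the future C3–C2–C1 unit; the new centre is planarised again in step 11, so its ratio does not matter.

Step 11
Reactants: 19 (3R,4R)-3-allyl-4-Ch-5-(Men-oxy)dihydrofuran-2(3H)-one
Product: 21 (3S,4R)-3-allyl-3-methyl-4-Ch-5-(Men-oxy)dihydrofuran-2(3H)-one, via lithium enolate 20 (not isolated)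
Conditions: LiN(i-Pr)2, THF/DMPU, −78 °C; MeI, −78 to −20 °C
Reagents that add atoms: iodomethane, CI
Why: Alkylation of the tetrasubstituted lactone enolate from the face anti to the adjacent C5 chain should place the methyl trans and the allyl group cis to the chain, which is the C4 configuration of the target.

Step 12
Reactants: 21 (3S,4R)-3-allyl-3-methyl-4-Ch-5-(Men-oxy)dihydrofuran-2(3H)-one
Product: 22 (3S,4R)-3-methyl-3-(2-oxopropyl)-4-Ch-5-(Men-oxy)dihydrofuran-2(3H)-one
Conditions: PdCl2 (10 mol %), CuCl (1 equiv), O2 (1 atm), DMF/H2O 7:1, rt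
Reagents that add atoms: water, O
Why: Tsuji–Wacker oxidation gives the methyl ketone (C2, C1) by Markovnikov attack of water on the terminal alkene; the trisubstituted C9=C11 alkene should not react.

Step 13
Reactants: 22 (3S,4R)-3-methyl-3-(2-oxopropyl)-4-Ch-5-(Men-oxy)dihydrofuran-2(3H)-one
Product: 25 methyl (1S,2S)-2-Ch-1-methyl-5-oxocyclohex-3-ene-1-carboxylate, via keto aldehyde ester 23 (not isolated), via aldol 24 (not isolated)
Conditions: NaOMe (0.5 equiv), MeOH, 0 °C to rt; AcOH quench
Reagents that add atoms: methanol, CO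
Why: Methoxide opens the acylal-type lactone to the methyl ester, the hemiacetal alkoxide collapses to the C10 aldehyde and menthol, and the intramolecular aldol condensation of the methyl ketone (the only mode that gives a six-membered ring) with E1cB dehydration closes ring A as the C1=C10 enone.

Step 14
Reactants: 25 methyl (1S,2S)-2-Ch-1-methyl-5-oxocyclohex-3-ene-1-carboxylate
Product: 26 methyl (1S,4S,5S,8R,9R,10S,11S,13R)-15-(tert-butyldimethylsilyloxy)-2-oxo-1,11-cyclohaliman-18-oate (H10 anti to H5; cyclobutane C1–C10–C9–C11 cis-fused to rings A and B)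
Conditions: hν (366 nm, Pyrex), degassed MeCN (5 mM), 0 °C
Reagents that add atoms: none
Why: Excitation and intersystem crossing give the twisted triplet enone, whose β-carbon C10 bonds to C9 in a chair-like six-membered array; spin inversion of the C1/C11 1,4-biradical and C1–C11 bonding complete the cyclobutane (closest known reaction type: intramolecular enone–alkene [2+2] photocycloaddition of a 1,7-diene with a three-atom tether on the carbon next to the β-carbon, which gives straight adducts by 1,6-closure). Ring B closes 6-exo by attack of C10 on C9, and the four-membered ring closes by combination of the C1 and C11 radicals, cis-fused to both six-membered rings. C10 and C1: bonding at C10 should be equatorial (trans A/B junction), because the quaternary C4 and the enone carbon C1 both stay equatorial on the forming ring B, and H1 follows from the cis four-ring fusion; C9: only a biradical with C11 axial on the C1 side can close and the others revert to 25, so C11 ends anti to C4 and the C20 methyl syn to the C17 methyl as in the target; C11 (expected cis to C20) is destroyed later. The step needs straight regiochemistry and the trans junction, since a cis junction would tie C11 to the C4 side and lead to the C9 epimer. The three-carbon tether (1,6- before 1,7-closure) should secure the first and the fully substituted C4 next to C5 the second, at the price of an axial C17 methyl in the closing chair. The alkene geometry has no influence, because C11 becomes a methylene in step 15.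

Step 15
Reactants: 26 methyl (1S,4S,5S,8R,9R,10S,11S,13R)-15-(tert-butyldimethylsilyloxy)-2-oxo-1,11-cyclohaliman-18-oate
Product: 28 methyl (4S,5S,8R,9S,10R,13R)-15-(tert-butyldimethylsilyloxy)-2-oxohaliman-18-oate, via diiodosamarium enolate 27 (not isolated)
Conditions: SmI2 (2.5 equiv), HMPA, MeOH (2 equiv), THF, −78 to 0 °C
Reagents that add atoms: none
Why: Reductive cyclobutyl ketone fragmentation: the C2 ketyl cleaves the strained C1–C11 bond, which is axial on ring A and aligned with the ketyl π-orbital, the C11 radical is reduced and protonated and the enolate protonated at C1, leaving C9 quaternary with its chain restored.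

Step 16
Reactants: 28 methyl (4S,5S,8R,9S,10R,13R)-15-(tert-butyldimethylsilyloxy)-2-oxohaliman-18-oate
Product: 29 methyl (4S,5S,8R,9S,13R)-15-(tert-butyldimethylsilyloxy)-2-oxohalim-1(10)-en-18-oate
Conditions: 2-iodoxybenzoic acid (IBX, 1.5 equiv), DMSO/toluene 1:2, 70 °C
Reagents that add atoms: none
Why: IBX dehydrogenation through the enol can only give the C1=C10 enone, because the other α-side ends at the quaternary C4, which has no hydrogen; the C10 stereocentre is removed.

Step 17
Reactants: 29 methyl (4S,5S,8R,9S,13R)-15-(tert-butyldimethylsilyloxy)-2-oxohalim-1(10)-en-18-oate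
Product: 30 methyl (4S,5S,8R,9S,13R)-15-hydroxy-2-oxohalim-1(10)-en-18-oate (CNP0157174.1)
Conditions: HF·pyridine, THF, 0 °C to rt
Reagents that add atoms: none
Why: Fluoride-mediated cleavage of the primary silyl ether under non-basic conditions, which should leave the enone, the ester and the γ-centre C5 untouched.

**Compound list**
1 | (R)-5-methoxy-3-methyl-5-oxopentanoic acid | OC(=O)C[C@@H](C)CC(=O)OC | starting material
2 | (S)-5-hydroxy-3-methylpentanoic acid (lithium salt before acidification) | OC(=O)C[C@@H](C)CCO | intermediate (not isolated)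
3 | (S)-4-methyltetrahydro-2H-pyran-2-one | O=C1C[C@@H](C)CCO1 | intermediate
4 | (S)-5-hydroxy-N-methoxy-N,3-dimethylpentanamide | CON(C)C(=O)C[C@@H](C)CCO | intermediate
5 | (S)-5-(tert-butyldimethylsilyloxy)-N-methoxy-N,3-dimethylpentanamide | CON(C)C(=O)C[C@@H](C)CCO[Si](C)(C)C(C)(C)C | intermediate
6 | (E)-2-bromobut-2-ene | C/C=C(\C)Br | starting material
7 | (Z)-but-2-en-2-yllithium | C/C=C(\C)[Li] | intermediate (not isolated)
8 | (2E,6S)-8-(tert-butyldimethylsilyloxy)-3,6-dimethyloct-2-en-4-one | C/C=C(\C)C(=O)C[C@@H](C)CCO[Si](C)(C)C(C)(C)C | intermediate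
9 | (2E,4R,6S)-8-(tert-butyldimethylsilyloxy)-3,6-dimethyloct-2-en-4-ol | C/C=C(\C)[C@H](O)C[C@@H](C)CCO[Si](C)(C)C(C)(C)C | intermediate
10 | 1-ethoxyvinyl ether of 9 (mixed ketene acetal) | C=C(OCC)O[C@@H](/C(C)=C/C)C[C@@H](C)CCO[Si](C)(C)C(C)(C)C | intermediate (not isolated)
11 | ethyl (3R,4E,7R)-9-(tert-butyldimethylsilyloxy)-3,4,7-trimethylnon-4-enoate | CCOC(=O)C[C@@H](C)/C(C)=C/C[C@@H](C)CCO[Si](C)(C)C(C)(C)C | intermediate
12 | (3R,4E,7R)-9-(tert-butyldimethylsilyloxy)-3,4,7-trimethylnon-4-en-1-ol | OCC[C@@H](C)/C(C)=C/C[C@@H](C)CCO[Si](C)(C)C(C)(C)C | intermediate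
13 | (3R,4E,7R)-1-bromo-9-(tert-butyldimethylsilyloxy)-3,4,7-trimethylnon-4-ene | BrCC[C@@H](C)/C(C)=C/C[C@@H](C)CCO[Si](C)(C)C(C)(C)C | intermediate
14 | 5-(menthyloxy)furan-2(5H)-one (one stereoisomer; the menthyl group and the acetal carbon are drawn without their configuration throughout) | O=C1C=CC(OC2CC(C)CCC2C(C)C)O1 | starting material
15 | Ch-magnesium bromide (Grignard reagent of 13) | Br[Mg]CC[C@@H](C)/C(C)=C/C[C@@H](C)CCO[Si](C)(C)C(C)(C)C | intermediate (not isolated)
16 | trimethylsilyl ketene acetal of 17 | C[Si](C)(C)OC1=C[C@@H](CC[C@@H](C)/C(C)=C/C[C@@H](C)CCO[Si](C)(C)C(C)(C)C)C(OC2CC(C)CCC2C(C)C)O1 | intermediate (not isolated)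
17 | (4R)-4-Ch-5-(Men-oxy)dihydrofuran-2(3H)-one | O=C1C[C@@H](CC[C@@H](C)/C(C)=C/C[C@@H](C)CCO[Si](C)(C)C(C)(C)C)C(OC2CC(C)CCC2C(C)C)O1 | intermediate
18 | lithium enolate of 17 | [Li]OC1=C[C@@H](CC[C@@H](C)/C(C)=C/C[C@@H](C)CCO[Si](C)(C)C(C)(C)C)C(OC2CC(C)CCC2C(C)C)O1 | intermediate (not isolated)
19 | (3R,4R)-3-allyl-4-Ch-5-(Men-oxy)dihydrofuran-2(3H)-one | O=C1[C@H](CC=C)[C@@H](CC[C@@H](C)/C(C)=C/C[C@@H](C)CCO[Si](C)(C)C(C)(C)C)C(OC2CC(C)CCC2C(C)C)O1 | intermediate
20 | lithium enolate of 19 | [Li]OC1=C(CC=C)[C@@H](CC[C@@H](C)/C(C)=C/C[C@@H](C)CCO[Si](C)(C)C(C)(C)C)C(OC2CC(C)CCC2C(C)C)O1 | intermediate (not isolated)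
21 | (3S,4R)-3-allyl-3-methyl-4-Ch-5-(Men-oxy)dihydrofuran-2(3H)-one | O=C1[C@@](C)(CC=C)[C@@H](CC[C@@H](C)/C(C)=C/C[C@@H](C)CCO[Si](C)(C)C(C)(C)C)C(OC2CC(C)CCC2C(C)C)O1 | intermediate
22 | (3S,4R)-3-methyl-3-(2-oxopropyl)-4-Ch-5-(Men-oxy)dihydrofuran-2(3H)-one | O=C1[C@@](C)(CC(C)=O)[C@@H](CC[C@@H](C)/C(C)=C/C[C@@H](C)CCO[Si](C)(C)C(C)(C)C)C(OC2CC(C)CCC2C(C)C)O1 | intermediate
23 | methyl (2S,3R,6R,7E,10R)-12-(tert-butyldimethylsilyloxy)-3-formyl-2,6,7,10-tetramethyl-2-(2-oxopropyl)dodec-7-enoate | COC(=O)[C@@](C)(CC(C)=O)[C@H](C=O)CC[C@@H](C)/C(C)=C/C[C@@H](C)CCO[Si](C)(C)C(C)(C)C | intermediate (not isolated)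
24 | methyl 2-Ch-3-hydroxy-1-methyl-5-oxocyclohexane-1-carboxylate (C4, C5 as in 25; carbinol C10 not defined) | COC(=O)[C@@]1(C)CC(=O)CC(O)[C@@H]1CC[C@@H](C)/C(C)=C/C[C@@H](C)CCO[Si](C)(C)C(C)(C)C | intermediate (not isolated)
25 | methyl (1S,2S)-2-Ch-1-methyl-5-oxocyclohex-3-ene-1-carboxylate | COC(=O)[C@@]1(C)CC(=O)C=C[C@@H]1CC[C@@H](C)/C(C)=C/C[C@@H](C)CCO[Si](C)(C)C(C)(C)C | intermediate
26 | methyl (1S,4S,5S,8R,9R,10S,11S,13R)-15-(tert-butyldimethylsilyloxy)-2-oxo-1,11-cyclohaliman-18-oate (trans A/B junction, cis-fused cyclobutane) | COC(=O)[C@@]1(C)CC(=O)[C@@H]3[C@@H]2[C@@H]1CC[C@@H](C)[C@]2(C)[C@H]3C[C@@H](C)CCO[Si](C)(C)C(C)(C)C | intermediate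
27 | diiodosamarium 1-en-2-olate of 28 | COC(=O)[C@@]1(C)CC(O[Sm](I)I)=C[C@@H]2[C@@H]1CC[C@@H](C)[C@]2(C)CC[C@@H](C)CCO[Si](C)(C)C(C)(C)C | intermediate (not isolated)
28 | methyl (4S,5S,8R,9S,10R,13R)-15-(tert-butyldimethylsilyloxy)-2-oxohaliman-18-oate | COC(=O)[C@@]1(C)CC(=O)C[C@@H]2[C@@H]1CC[C@@H](C)[C@]2(C)CC[C@@H](C)CCO[Si](C)(C)C(C)(C)C | intermediate
29 | methyl (4S,5S,8R,9S,13R)-15-(tert-butyldimethylsilyloxy)-2-oxohalim-1(10)-en-18-oate | COC(=O)[C@@]1(C)CC(=O)C=C2[C@@H]1CC[C@@H](C)[C@]2(C)CC[C@@H](C)CCO[Si](C)(C)C(C)(C)C | intermediate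
30 | methyl (4S,5S,8R,9S,13R)-15-hydroxy-2-oxohalim-1(10)-en-18-oate (CNP0157174.1) | COC(=O)[C@@]1(C)CC(=O)C=C2[C@@H]1CC[C@@H](C)[C@]2(C)CC[C@@H](C)CCO | target

Total step count: 17. Longest linear sequence: 17 steps (from 1).

**Steps most likely to fail**

Step 14. Ring B may close on the tether face (cis junction), which ties C11 to the C4 side and gives the C9 epimer. The first bond may also form at the less substituted C11 (seven-membered, crossed mode), or the 1,4-biradical may disproportionate instead of closing. Fallback: from 25, a metal-hydride hydrogen-atom-transfer radical conjugate cyclisation (Fe(acac)3, PhSiH3, EtOH/ethylene glycol, 60 °C). Hydrogen-atom transfer to C11 gives the tertiary C9 radical, which adds 6-exo to the β-carbon C10 of the ground-state enone. Axial attack from the tether face with the larger C11 arm turned away from C4 should give the cis-fused ketone F1 with the C9 configuration of the target. F1 is then dehydrogenated under the conditions of step 16, which removes C10 as a stereocentre, and the route is rejoined at 29.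

Step 13. C5 may epimerise through the enolate of the free C10 aldehyde before ring closure (or by γ-deprotonation of the enone afterwards), and the ketone enolate may attack the lactone carbonyl. Fallback: from 22, kinetic enolisation of the methyl ketone (LiN(i-Pr)2, −78 °C, lithium enolate F2) and silylation (TMSCl) give the silyl enol ether F3. Catalytic TMSOTf (CH2Cl2, −78 °C) ionises the menthyl acetal and a Mukaiyama-type addition forms C1–C10, giving the bridged keto lactone F4 without a free enolisable aldehyde. DBU opens the β-acyloxy ketone by E1cB elimination to the enone acid F5, and TMSCHN2/MeOH gives 25.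

Step 11. Facial selectivity may be poor or reversed if the menthyloxy group, which is cis to the incoming methyl, outweighs the C5 chain; this would give the C4 epimer. Fallback: from 17, the two alkylations are run in the opposite order so that the acetal group becomes the controlling element. Enolate 18 is methylated (MeI) to the 3-methyl lactone F6; deprotonation gives the lithium enolate F7, and allyl bromide then enters last on the face syn to the chain, which returns the route at 21.

Further compounds
F1 | step 14 | methyl (4S,5S,8R,9S,10S,13R)-15-(tert-butyldimethylsilyloxy)-2-oxohaliman-18-oate (cis A/B junction) | COC(=O)[C@@]1(C)CC(=O)C[C@H]2[C@@H]1CC[C@@H](C)[C@]2(C)CC[C@@H](C)CCO[Si](C)(C)C(C)(C)C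
F2 | step 13 | lithium enolate (terminal) of methyl ketone 22 | O=C1[C@@](C)(CC(=C)O[Li])[C@@H](CC[C@@H](C)/C(C)=C/C[C@@H](C)CCO[Si](C)(C)C(C)(C)C)C(OC2CC(C)CCC2C(C)C)O1
F3 | step 13 | trimethylsilyl enol ether (terminal) of 22 | O=C1[C@@](C)(CC(=C)O[Si](C)(C)C)[C@@H](CC[C@@H](C)/C(C)=C/C[C@@H](C)CCO[Si](C)(C)C(C)(C)C)C(OC2CC(C)CCC2C(C)C)O1
F4 | step 13 | bridged keto lactone (C18–O–C10 lactone across ring A, C2 ketone) | O=C1O[C@@H]2CC(=O)C[C@@]1(C)[C@H]2CC[C@@H](C)/C(C)=C/C[C@@H](C)CCO[Si](C)(C)C(C)(C)C
F5 | step 13 | (1S,2S)-2-Ch-1-methyl-5-oxocyclohex-3-ene-1-carboxylic acid | OC(=O)[C@@]1(C)CC(=O)C=C[C@@H]1CC[C@@H](C)/C(C)=C/C[C@@H](C)CCO[Si](C)(C)C(C)(C)C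
F6 | step 11 | (3R,4R)-3-methyl-4-Ch-5-(Men-oxy)dihydrofuran-2(3H)-one | O=C1[C@H](C)[C@@H](CC[C@@H](C)/C(C)=C/C[C@@H](C)CCO[Si](C)(C)C(C)(C)C)C(OC2CC(C)CCC2C(C)C)O1
F7 | step 11 | lithium enolate of F6 | [Li]OC1=C(C)[C@@H](CC[C@@H](C)/C(C)=C/C[C@@H](C)CCO[Si](C)(C)C(C)(C)C)C(OC2CC(C)CCC2C(C)C)O1
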